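The side chain is cut between C2′ and C3′ (numbered outward from C3 of the δ-lactone ring), two unactivated CH2 groups. The key step is a one-pot hydroboration/alkyl–alkyl Suzuki–Miyaura coupling: 9-BBN adds only to the terminal double bond of (Z)-trideca-1,4-diene, and the resulting primary borane is coupled with the primary bromide of (S)-3-(2-bromoethyl)-8-methoxyisochroman-1-one. Two features are exploited: C3′=C4′ can be a vinyl group separated by one CH2 (C5′) from the (Z)-C6′=C7′ alkene, so a skipped diene is a latent C3′ nucleophile; and C2′ is γ to the ring oxygen on C3, so no β-elimination threatens. C3 comes from a chiral C4 bromo-epoxide; BCl3 demethylation ends the route.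

Key step: step 3

Remark on the chemistry: epoxide 2, (R)-2-(2-bromoethyl)oxirane, is assumed to be purchasable in enantiopure form. The C3 descriptor changes along the route (R in 2, S in 4 and 5, R in 11 and 12) only because the CIP priorities change; the spatial arrangement is the same throughout.

Step 1
Reactants: 1 methyl 2-bromo-6-methoxybenzoate; 2 (R)-2-(2-bromoethyl)oxirane
Product: 5 (S)-3-(2-bromoethyl)-8-methoxyisochroman-1-one, via arylmagnesium chloride 3 (not isolated), via chloromagnesium alkoxide 4 (not isolated)
Conditions: iPrMgCl·LiCl (1.1 equiv), THF, −20 °C; then CuI (10 mol%), 2 (1.2 equiv), −30 → 0 °C; 1 M HCl work-up; crude with cat. TsOH, toluene, 50 °C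
Reagents that add atoms: none
Why: Bromine–magnesium exchange (turbo-Grignard, assisted by the ortho ester) gives 3, whose copper-catalysed SN2 epoxide opening at the unsubstituted CH2 (faster than attack at the primary C–Br at low temperature) leaves the C–O stereocentre of 2 untouched, and alkoxide 4 then closes the six-membered lactone on the neighbouring methyl ester (lactonisation, completed by acid).

Step 2
Reactants: 6 nonanal; 7 but-3-en-1-yltriphenylphosphonium bromide
Product: 9 (Z)-trideca-1,4-diene, via phosphorus ylide 8 (not isolated)
Conditions: 7, NaHMDS (1.0 equiv), THF, 0 °C; then 6, −78 °C → rt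
Reagents that add atoms: none
Why: Wittig reaction of the non-stabilised, lithium-free ylide 8 with an unbranched aldehyde at −78 °C runs under kinetic control through the cis-oxaphosphetane and should give the (Z)-C4=C5 alkene, the terminal vinyl group being a spectator.

Step 3
Reactants: 9 (Z)-trideca-1,4-diene; 5 (S)-3-(2-bromoethyl)-8-methoxyisochroman-1-one
Product: 11 (R)-8-methoxy-3-[(Z)-pentadec-6-en-1-yl]isochroman-1-one, via B-alkyl-9-BBN 10 (not isolated)
Conditions: 9 (1.4 equiv), 9-BBN (1.3 equiv B–H), THF, 0 °C → rt; then 5 (1.0 equiv), Pd(OAc)2 (4 mol%), PCy3 (8 mol%), K3PO4·H2O (1.5 equiv), THF, rt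
Reagents that add atoms: none
Why: 9-BBN hydroborates the monosubstituted C1=C2 of skipped diene 9 anti-Markovnikov and much faster than the cis-disubstituted C4=C5, giving primary alkylborane 10; the hydrated phosphate turns 10 into a borate that transmetalates to the alkylpalladium(II) bromide formed by SN2-type oxidative addition of Pd(0)/PCy3 to the primary C–Br of 5, and reductive elimination forms the CH2–CH2 bond. The closest known reaction type is the room-temperature alkyl–alkyl Suzuki–Miyaura coupling of B-alkyl-9-BBN reagents with unactivated primary alkyl bromides that carry β-hydrogens (Pd(OAc)2/PCy3/K3PO4·H2O). No ring is closed and no stereocentre is formed; the C3 stereocentre is γ to the reacting carbon and not involved, and the (Z)-alkene is carried through unchanged. The step needs chemoselectivity in the hydroboration (terminal over internal alkene), secured by the steric demand of 9-BBN used in slight deficit to the diene, and C–C coupling over β-hydride elimination, secured by the bulky electron-rich PCy3. The lactone and aryl methyl ether should tolerate the mild heterogeneous base, and because the oxygen on C3 is γ rather than β to palladium, β-alkoxide elimination is not possible.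

Step 4
Reactants: 11 (R)-8-methoxy-3-[(Z)-pentadec-6-en-1-yl]isochroman-1-one
Product: 12 (R)-8-hydroxy-3-[(Z)-pentadec-6-en-1-yl]isochroman-1-one
Conditions: BCl3 (1 M in CH2Cl2, 2.5 equiv), CH2Cl2, −78 → 0 °C; aq. NaHCO3 work-up
Reagents that add atoms: none
Why: BCl3 chelates between the lactone carbonyl and the peri 8-methoxy oxygen and chloride removes the methyl group (Lewis-acid cleavage of an ortho-carbonyl aryl methyl ether), conditions under which the isolated (Z)-alkene, the lactone and the C3 stereocentre should stay untouched.

Compound list
1 | methyl 2-bromo-6-methoxybenzoate | COC(=O)c1c(Br)cccc1OC | starting material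
2 | (R)-2-(2-bromoethyl)oxirane | BrCC[C@@H]1CO1 | starting material
3 | [3-methoxy-2-(methoxycarbonyl)phenyl]magnesium chloride (LiCl complex, not isolated) | COC(=O)c1c([Mg]Cl)cccc1OC | intermediate
4 | chloromagnesium alkoxide of methyl 2-[(2S)-4-bromo-2-hydroxybutyl]-6-methoxybenzoate (not isolated) | BrCC[C@@H](O[Mg]Cl)Cc1cccc(OC)c1C(=O)OC | intermediate
5 | (S)-3-(2-bromoethyl)-8-methoxyisochroman-1-one | BrCC[C@@H]1Cc2cccc(OC)c2C(=O)O1 | intermediate
6 | nonanal | CCCCCCCCC=O | starting material
7 | but-3-en-1-yltriphenylphosphonium bromide | C=CCC[P+](c1ccccc1)(c1ccccc1)c1ccccc1.[Br-] | starting material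
8 | but-3-en-1-ylidenetriphenylphosphorane (ylide, not isolated) | C=CCC=P(c1ccccc1)(c1ccccc1)c1ccccc1 | intermediate
9 | (Z)-trideca-1,4-diene | CCCCCCCC/C=C\CC=C | intermediate
10 | B-[(Z)-tridec-4-en-1-yl]-9-borabicyclo[3.3.1]nonane (not isolated) | CCCCCCCC/C=C\CCCB1C2CCCC1CCC2 | intermediate
11 | (R)-8-methoxy-3-[(Z)-pentadec-6-en-1-yl]isochroman-1-one | CCCCCCCC/C=C\CCCCC[C@@H]1Cc2cccc(OC)c2C(=O)O1 | intermediate
12 | (R)-8-hydroxy-3-[(Z)-pentadec-6-en-1-yl]isochroman-1-one | CCCCCCCC/C=C\CCCCC[C@@H]1Cc2cccc(O)c2C(=O)O1 | target

Total step count: 4
Longest linear sequence: 3 steps (step 1 or step 2, then steps 3 and 4)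

Steps most likely to fail

Step 3 (key step). What may go wrong: β-hydride elimination or reduction of the alkylpalladium species formed from 5, slow transmetalation of the borate, or partial hydroboration of the internal alkene. Fallback: an alkyl–alkyl Negishi coupling that forms the same bond with the roles of the two carbons exchanged. It sets out from borane 10 and bromide 5 and returns at 11. Borane 10 is oxidised (NaOH, H2O2, THF, 0 °C) to (Z)-tridec-4-en-1-ol F1, which is converted (PPh3, I2, imidazole, CH2Cl2, 0 °C) into (Z)-1-iodotridec-4-ene F2. Bromide 5 is converted by zinc insertion (Zn dust, LiCl, THF, 50 °C) into {2-[(S)-8-methoxy-1-oxoisochroman-3-yl]ethyl}zinc bromide F3. F3 and F2 are then coupled with Pd-PEPPSI-IPr (THF/NMP, rt) to give 11.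

Step 1. What may go wrong: incomplete bromine–magnesium exchange, attack of the Grignard reagent on the ester, or loss of the epoxide through halide opening or reaction at its C–Br bond. Fallback: directed ortho-metalation of an amide in place of halogen–metal exchange of an ester. It sets out from epoxide 2 and returns at lactone 5. Purchased N,N-diethyl-2-methoxybenzamide (CCN(CC)C(=O)c1ccccc1OC) is lithiated ortho to the amide (s-BuLi, TMEDA, THF, −78 °C) and the aryllithium is added to 2 with BF3·OEt2 at −78 °C to give N,N-diethyl-2-[(2S)-4-bromo-2-hydroxybutyl]-6-methoxybenzamide F4. F4 is lactonised (TsOH·H2O, toluene, reflux) to 5 with loss of diethylamine.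

Step 2. What may go wrong: erosion of Z-selectivity, giving an E isomer that is hard to separate, or base-induced migration of the terminal double bond. Fallback: the Z-alkene is made by alkyne semi-hydrogenation instead of a Wittig reaction. It sets out from nonanal 6 and returns at diene 9. Ohira–Bestmann homologation of 6 (dimethyl (1-diazo-2-oxopropyl)phosphonate, K2CO3, MeOH, rt) should give dec-1-yne F5. Copper-mediated allylation (allyl bromide, CuI, K2CO3, NaI, DMF, rt) should give tridec-1-en-4-yne F6. Lindlar semi-hydrogenation (H2, Pd/CaCO3–Pb, quinoline, hexane) should then give 9.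

Further compounds
F1 | step 3 | (Z)-tridec-4-en-1-ol | CCCCCCCC/C=C\CCCO
F2 | step 3 | (Z)-1-iodotridec-4-ene | CCCCCCCC/C=C\CCCI
F3 | step 3 | {2-[(S)-8-methoxy-1-oxoisochroman-3-yl]ethyl}zinc bromide | Br[Zn]CC[C@@H]1Cc2cccc(OC)c2C(=O)O1
F4 | step 1 | N,N-diethyl-2-[(2S)-4-bromo-2-hydroxybutyl]-6-methoxybenzamide | BrCC[C@@H](O)Cc1cccc(OC)c1C(=O)N(CC)CC
F5 | step 2 | dec-1-yne | CCCCCCCCC#C
F6 | step 2 | tridec-1-en-4-yne | CCCCCCCCC#CCC=C
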